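Compound numbers used throughout: resorcinol 1, 3-iodophenylacetic acid 2, deoxybenzoin 3, hydroxy-isoflavone 4, 2-(trimethylsilyl)ethanol 5, aryl iodide 6, (R)-citronellal 7, enol nonaflate 8, alkyne 9, hydroxylamine salt 10, N–O reagent 11, alkynyl bis-ether 12, Z-alkenyl bis-ether 13, target 14.

## The problem

Target 14 is daidzein (ring A fused to the pyranone ring C, ring B on C3) that carries a (1Z,3R)-3,7-dimethylocta-1,6-dienyl chain on C3' of ring B, next to the C4' hydroxyl. The rings are joined in the ordinary isoflavone way; the difficulty sits on ring B, a 1,3,4-trisubstituted benzene with oxygen on C4' and an alkenyl carbon on the neighbouring C3'. The single stereocenter C3'' is allylic, far from every other functional group and without a partner that could induce it, so it must be bought with the chain and kept away from any process that moves a multiple bond through it. The C1''=C2'' double bond must be Z, the less stable geometry of a styrene, and therefore has to come from a kinetically controlled reaction. Late intermediates are fragile: the Z-styrene ortho to a free phenol and the C6''=C7'' trisubstituted alkene do not tolerate strong acid, the Z alkene isomerises under metals, radicals or light, and the chromone is opened at C2 by hard nucleophiles. The two phenols need masks that survive carbonate at 100 °C and palladium but leave without acid or hydrogenolysis. The feature that opens a short route is the environment of C3': C4' on one side is to carry oxygen, while C2' on the other side is wedged between C3' and the ring C-bearing C1'. An aryl iodide at C3' therefore offers one accessible ortho C–H bond, the one that must become C–O, and the iodide carbon itself is where C1'' has to be attached.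

## Retrosynthesis

**14 from 13.** The last disconnection leaves the skeleton alone: the two phenolic O–H bonds of 14 are traced back to the O–CH2 bonds of the bis[2-(trimethylsilyl)ethyl] ether 13. The oxygen on C4' will arrive as an O-alkyl group, so that alkyl group must leave without acid and without hydrogen. A methyl or benzyl ether would need boron halides or hydrogenolysis, which the Z-styrene and the C6''=C7'' alkene would not survive; a 2-silylethyl ether fragments with fluoride. The same group on O7 lets one operation free both phenols. The forward step must cleave two aryl ethers without opening the chromone or moving the Z double bond.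

**13 from 12.** The Z double bond is traced back to the triple bond of alkyne 12 (two C–H bonds cut). Compared with a Z-selective Wittig reaction of a ring B aldehyde or coupling of a preformed Z-alkenyl metal, the alkyne has three advantages. Syn addition of hydrogen gives Z by mechanism, a triple bond has no geometry to lose in the hot basic step before it, and a terminal alkyne is an established terminating partner for aryl–palladium species. The size is unchanged, but the only stereochemical element besides C3'' is postponed to the penultimate step. The forward reaction has to stop at the alkene and leave the C6''=C7'' alkene and the C2=C3 bond of ring C alone.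

**12 from 6, 11 and 9.** The two bonds that define ring B are cut together: C4'–O and C3'–C1''. Cutting only C3'–C1'' would lead to a 3'-iodo-4'-alkoxy isoflavone and a conventional alkynylation, which merely hands the ortho O/C problem to a separately built ring B. Cutting both leaves aryl iodide 6 (ring B carries only iodine), the oxygen electrophile 11 and alkyne 9: three pieces of similar size, each one or two steps from commerce, none containing the Z alkene. The forward step asks a great deal. A palladium/norbornene relay must functionalise C4'–H and not C2'–H, must transfer a 2-silylethoxy group from nitrogen to carbon, and must terminate on C3' with the alkyne only after that.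

**6 from 4 and 5; 4 from 1 and 2 through 3.** In 6 the O7–CH2 bond is cut to phenol 4 and alcohol 5 (Mitsunobu etherification forward). Ring C of 4 is then taken apart in the classical way: O1–C2 and C2–C3 to a one-carbon electrophile and deoxybenzoin 3, and C4–C4a of 3 to resorcinol 1 and 3-iodophenylacetic acid 2. Building ring C late around an elaborated ring B was rejected, because the chromone is the robust part and is best made first, when a Lewis acid can harm nothing. The iodine is bought in place on 2, so its position never has to be controlled. The forward reactions need acylation of 1 at C4 and tolerance of the aryl iodide.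

**9 from 7 through 8.** Alkyne 9 has the skeleton and configuration of (R)-citronellal 7; C1 and C2 of the aldehyde become the triple bond. The triple bond is traced to enol sulfonate 8 and its C1–O bond to the aldehyde carbonyl. No carbon–carbon bond is made, in contrast to homologation of the lower aldehyde, which would first require 7 to be shortened by one carbon. The stereocenter is bought. The forward reaction needs a base that eliminates the sulfonate without isomerising the alkyne through C3.

**11 from 10.** The two N–S bonds of 11 are cut, leading to the commercial salt 10 and a sulfonyl chloride. O-Alkylation of an N-hydroxy bis-sulfonimide would require that acid to be prepared first. The forward reaction is a double N-sulfonylation.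

## Roads not taken

Alternative 1: The C1''=C2'' double bond is cut instead of the bonds to ring B.
- **Forward key step.** In the diene ester A1, 4-bromo-2-vinylphenyl (R)-4-methylhex-5-enoate, the future O4' tethers the two terminal alkenes. Ring-closing metathesis with the second-generation Grubbs catalyst would close the nine-membered benzo-fused lactone A2 with loss of the two terminal methylene groups, the ring holding the new double bond Z.
- **Merits.** The Z geometry follows from ring size and not from stopping a hydrogenation, every reaction type is precedented, and the ortho O/C pattern of ring B comes from a simple ortho-vinylphenol.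
- **Weak points.** A nine-membered ring is a strained medium ring that needs high dilution and competes with oligomerisation. One reacting alkene is a styrene and the other carries an allylic branch. The acid part of A1 is not a chiral-pool compound, so C3'' must be made. After A2 the lactone must still be opened, its carbonyl C6'' turned into the isopropylidene terminus, ring B joined to ring C at the bromine-bearing carbon, and the phenols handled, roughly doubling the length.
- **Comparison.** This road is the safer one in precedent, and its Z control is structural. The chosen plan sets against it convergence in seven steps, C3'' taken from 7 in one operation, and a semihydrogenation that is itself among the most dependable routes to a Z-styrene.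

Alternative 2: Ring C is cut at O1–C8a and C4–C4a.
- **Forward key step.** Fluoride would turn the silylaryl bis-triflate A4 into an aryne with a triflyloxy group beside the triple bond. The enolate oxygen of the β-hydroxyacrylate A5, which already holds ring B with its alkynyl chain and an allyl ether, adds at the remote aryne carbon (future C8a). The aryl anion formed next to the triflate then closes ring C on the ester to give the 5-triflyloxy isoflavone A3.
- **Merits.** It is a convergent, mild ring C assembly whose regiochemistry is set by the triflate, and the allyl ethers can later be removed under neutral conditions with zerovalent palladium, gentler than the fluoride cleavage used here.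
- **Weak points.** The target has no oxygen on C5, so the directing triflate must be reduced off in the presence of an alkyne and allyl ethers. A4 needs a multistep synthesis. O- versus C-arylation of the ambident enolate is uncertain. The ring B problem is only transferred to A5, which must be made by ordinary iodination and alkynylation. The Z alkene would still need semihydrogenation, now beside monosubstituted allyl alkenes.
- **Comparison.** The invention is spent on the ring that is easiest to make. The chosen plan uses its one unprecedented step where the structure is actually difficult, and its fluoride deprotection, though harsher than allyl removal, involves no extra group.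

Alternative 3: Ring C is cut at O1–C2 and C2=C3.
- **Forward key step.** The keto-stabilised ylide A7, with a free ring A phenol ortho to the ketone, would be O-formylated by a mixed formic anhydride. The ylide carbon then attacks the formate carbonyl in an intramolecular Wittig reaction, expelling the phosphine oxide and giving the bis-silyl ether A6 of the target.
- **Merits.** Ring C closes under nearly neutral conditions at the end, and the silyl ethers of A6 leave with fluoride at low temperature. That is a clear advantage over the heated cleavage of 13.
- **Weak points.** Olefination of an ester carbonyl by a doubly stabilised, fully substituted ylide is slow, and aryl formates are labile. A7 must be made from an α-halogenated deoxybenzoin, and halogenation is not compatible with the Z-styrene and the trisubstituted alkene. The chain would therefore ride through a long linear sequence or be added after ylide formation. The ortho O/C pattern of ring B and the Z alkene are left to other chemistry.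
- **Comparison.** The chosen plan accepts an O-alkyl protecting group, because that is what oxygen transfer can deliver, and in return makes the chromone first and the sensitive alkene last.

Key step: step 5

Assumption: salt 10 and the mediator 1-methylbicyclo[2.2.1]hept-2-ene are taken as purchasable, the mediator is recovered unchanged, and both geometric isomers of 8 eliminate to 9.

## Route

Step 1
Reactants: 1 resorcinol; 2 3-iodophenylacetic acid
Product: 4 7-hydroxy-3-(3-iodophenyl)-4H-chromen-4-one, via deoxybenzoin 3 (not isolated)
Conditions: BF3·OEt2 (neat), 85 °C; then DMF, MsCl, 50 to 80 °C; poured into water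
Reagents that add atoms: N,N-dimethylformamide, CN(C)C=O
Why: Friedel–Crafts acylation of resorcinol in BF3·OEt2 goes para to one hydroxyl and ortho to the other and gives the chelated deoxybenzoin 3; the Vilsmeier-type iminium salt from DMF and MsCl then formylates the activated methylene and the ortho phenol closes ring C with loss of dimethylamine (one-pot deoxybenzoin route to isoflavones). The aryl iodide is inert to these conditions.

Step 2
Reactants: 4 7-hydroxy-3-(3-iodophenyl)-4H-chromen-4-one; 5 2-(trimethylsilyl)ethanol
Product: 6 3-(3-iodophenyl)-7-[2-(trimethylsilyl)ethoxy]-4H-chromen-4-one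
Conditions: PPh3, DIAD, THF, 0 °C to rt
Reagents that add atoms: none
Why: Mitsunobu etherification of the acidic 7-OH, the only hydroxyl in 4, with a primary alcohol; the neutral conditions avoid the elimination that 2-silylethyl halides suffer under basic alkylation.

Step 3
Reactants: 7 (R)-citronellal
Product: 9 (3R)-3,7-dimethyloct-6-en-1-yne, via enol nonaflate 8 (not isolated)
Conditions: nonafluorobutane-1-sulfonyl fluoride (1.2 equiv), tert-butylimino-tri(pyrrolidino)phosphorane (2.3 equiv), DMF, −20 °C to rt; pentane extraction, careful distillation
Reagents that add atoms: none
Why: One-pot conversion of an enolisable aldehyde into a terminal alkyne: the phosphazene base forms the enolate, O-sulfonylation gives alkenyl nonaflate 8, and a second equivalent of base eliminates nonaflate across C1–C2. C3 is neither enolised nor part of the elimination, so the R configuration of 7 passes unchanged into 9.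

Step 4
Reactants: 10 O-[2-(trimethylsilyl)ethyl]hydroxylamine hydrochloride
Product: 11 N,N-bis(methylsulfonyl)-O-[2-(trimethylsilyl)ethyl]hydroxylamine
Conditions: MsCl (2.5 equiv), Et3N (4 equiv), DMAP (cat.), CH2Cl2, 0 °C to rt
Reagents that add atoms: methanesulfonyl chloride, CS(=O)(=O)Cl
Why: Double N-sulfonylation of an O-alkylhydroxylamine: the first mesylation gives an acidic N-alkoxysulfonamide that Et3N deprotonates for the second; the silylethyl group is untouched in the absence of fluoride or acid.

Step 5
Reactants: 6 3-(3-iodophenyl)-7-[2-(trimethylsilyl)ethoxy]-4H-chromen-4-one; 11 N,N-bis(methylsulfonyl)-O-[2-(trimethylsilyl)ethyl]hydroxylamine; 9 (3R)-3,7-dimethyloct-6-en-1-yne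
Product: 12 3-{3-[(3R)-3,7-dimethyloct-6-en-1-yn-1-yl]-4-[2-(trimethylsilyl)ethoxy]phenyl}-7-[2-(trimethylsilyl)ethoxy]-4H-chromen-4-one
Conditions: Pd(OAc)2 (10 mol%), tri(2-furyl)phosphine (25 mol%), 1-methylbicyclo[2.2.1]hept-2-ene (1 equiv), Cs2CO3 (3 equiv), 11 (1.5 equiv), 9 (1.5 equiv, added slowly), 1,4-dioxane, 100 °C
Reagents that add atoms: none
Why: Proposed new method: zerovalent palladium inserts into the C3'–I bond of 6, the bridgehead-substituted norbornene inserts into the aryl–palladium bond, and C–H palladation at C4' gives a five-membered aryl–norbornyl palladacycle of divalent palladium; this electron-rich palladacycle attacks the oxygen of 11 with the bis(sulfonyl)amide as leaving group, and the resulting alkoxide of tetravalent palladium forms the C4'–O bond by reductive elimination; β-carbon elimination then expels the norbornene, and the aryl–palladium species at C3' is intercepted by alkyne 9 (deprotonated by Cs2CO3), C3'–C1'' reductive elimination returning zerovalent palladium. The closest known reaction type is the palladium/norbornene (Catellani-type) ortho C–H alkoxylation of aryl iodides with N,N-bis(sulfonyl)-O-alkylhydroxylamines, established for simple groups such as methoxy, combined with alkynyl ipso termination in the same manifold. What is new is transfer of a fluoride-cleavable 2-(trimethylsilyl)ethoxy group, which should be feasible because the carbon on oxygen is still an unhindered primary CH2, silicon is two atoms from the reacting oxygen, and no fluoride is present. No ring is closed and no stereocenter is created; the R centre of 9 is not acidic under carbonate and takes part in no bond change. The step needs site selectivity between the two ortho C–H bonds and clean mono-functionalisation: C2' is wedged between the palladium-bearing carbon and ring C on C1', so palladation goes to C4', and the bridgehead substituent speeds norbornene extrusion after one ortho group is in place and blocks a second cycle. Chemoselectivity rests on norbornene insertion outrunning direct alkynylation of the first aryl–palladium iodide (no copper, slow addition of 9) and on C–O reductive elimination outrunning β-hydride loss from the alkoxide, as it does for methoxide.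

Step 6
Reactants: 12 3-{3-[(3R)-3,7-dimethyloct-6-en-1-yn-1-yl]-4-[2-(trimethylsilyl)ethoxy]phenyl}-7-[2-(trimethylsilyl)ethoxy]-4H-chromen-4-one
Product: 13 3-{3-[(1Z,3R)-3,7-dimethylocta-1,6-dien-1-yl]-4-[2-(trimethylsilyl)ethoxy]phenyl}-7-[2-(trimethylsilyl)ethoxy]-4H-chromen-4-one
Conditions: H2 (1 atm), Pd on CaCO3 poisoned with Pb(OAc)2, quinoline, EtOAc, rt, stopped after one equivalent of H2
Reagents that add atoms: none
Why: Lindlar-type semihydrogenation: syn delivery of hydrogen on the poisoned palladium surface gives the Z alkene; the trisubstituted C6''=C7'' alkene and the C2=C3 bond of ring C are not reduced on this catalyst, and C3'' is untouched.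

Step 7
Reactants: 13 3-{3-[(1Z,3R)-3,7-dimethylocta-1,6-dien-1-yl]-4-[2-(trimethylsilyl)ethoxy]phenyl}-7-[2-(trimethylsilyl)ethoxy]-4H-chromen-4-one
Product: 14 3-{3-[(1Z,3R)-3,7-dimethylocta-1,6-dien-1-yl]-4-hydroxyphenyl}-7-hydroxy-4H-chromen-4-one
Conditions: CsF (6 equiv), DMF, 80 °C; then aq. NH4Cl
Reagents that add atoms: none
Why: Fluoride attacks silicon and each 2-silylethyl aryl ether fragments to fluorotrimethylsilane, ethylene and the phenoxide (fluoride-induced β-elimination); no acid is involved, so the Z-styrene, the trisubstituted alkene and the stereocenter are left as they are.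

## Compound list

1 | resorcinol (benzene-1,3-diol) | Oc1cccc(O)c1 | starting material
2 | 3-iodophenylacetic acid | OC(=O)Cc1cccc(I)c1 | starting material
3 | 1-(2,4-dihydroxyphenyl)-2-(3-iodophenyl)ethanone (deoxybenzoin, not isolated) | O=C(Cc1cccc(I)c1)c1ccc(O)cc1O | intermediate
4 | 7-hydroxy-3-(3-iodophenyl)-4H-chromen-4-one | O=c1c(-c2cccc(I)c2)coc2cc(O)ccc12 | intermediate
5 | 2-(trimethylsilyl)ethanol | C[Si](C)(C)CCO | starting material
6 | 3-(3-iodophenyl)-7-[2-(trimethylsilyl)ethoxy]-4H-chromen-4-one | C[Si](C)(C)CCOc1ccc2c(c1)occ(-c1cccc(I)c1)c2=O | intermediate
7 | (R)-citronellal, (3R)-3,7-dimethyloct-6-enal | CC(C)=CCC[C@@H](C)CC=O | starting material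
8 | (3R)-3,7-dimethylocta-1,6-dien-1-yl nonafluorobutane-1-sulfonate (E/Z mixture at C1=C2, not isolated) | CC(C)=CCC[C@@H](C)C=COS(=O)(=O)C(F)(F)C(F)(F)C(F)(F)C(F)(F)F | intermediate
9 | (3R)-3,7-dimethyloct-6-en-1-yne | C#C[C@H](C)CCC=C(C)C | intermediate
10 | O-[2-(trimethylsilyl)ethyl]hydroxylamine hydrochloride | C[Si](C)(C)CCON.Cl | starting material
11 | N,N-bis(methylsulfonyl)-O-[2-(trimethylsilyl)ethyl]hydroxylamine | CS(=O)(=O)N(OCC[Si](C)(C)C)S(C)(=O)=O | intermediate
12 | 3-{3-[(3R)-3,7-dimethyloct-6-en-1-yn-1-yl]-4-[2-(trimethylsilyl)ethoxy]phenyl}-7-[2-(trimethylsilyl)ethoxy]-4H-chromen-4-one | CC(C)=CCC[C@@H](C)C#Cc1cc(-c2coc3cc(OCC[Si](C)(C)C)ccc3c2=O)ccc1OCC[Si](C)(C)C | intermediate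
13 | 3-{3-[(1Z,3R)-3,7-dimethylocta-1,6-dien-1-yl]-4-[2-(trimethylsilyl)ethoxy]phenyl}-7-[2-(trimethylsilyl)ethoxy]-4H-chromen-4-one | CC(C)=CCC[C@@H](C)/C=C\c1cc(-c2coc3cc(OCC[Si](C)(C)C)ccc3c2=O)ccc1OCC[Si](C)(C)C | intermediate
14 | 3-{3-[(1Z,3R)-3,7-dimethylocta-1,6-dien-1-yl]-4-hydroxyphenyl}-7-hydroxy-4H-chromen-4-one (CNP0200226.1) | CC(C)=CCC[C@@H](C)/C=C\c1cc(-c2coc3cc(O)ccc3c2=O)ccc1O | target

## Step count and risks

Total: 7 steps. Longest linear sequence: 5 steps (steps 1, 2, 5, 6, 7 from resorcinol); steps 3 and 4 each feed step 5 directly.

**Step 5 (key step, new method).**
- **Risk.** Oxygen transfer from the bulkier O-alkyl reagent may be slower than collapse of the palladacycle by C–C reductive elimination onto the norbornyl carbon, or than β-hydride loss from the alkoxide. The alkyne may couple at C3' before the norbornene relay has started. Norbornene extrusion may be incomplete with only one ortho substituent. The first variable to change would be the mediator (a 7-bromo norbornene is the one associated with the known methoxylation).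
- **Fallback (known chemistry only).** It sets out from 1 and returns at 12. Acylation of 1 with commercial 4-hydroxy-3-iodophenylacetic acid (OC(=O)Cc1ccc(O)c(I)c1) in BF3·OEt2 and ring closure with DMF and MsCl, as in step 1, would lead through 1-(2,4-dihydroxyphenyl)-2-(4-hydroxy-3-iodophenyl)ethanone F1 to 7-hydroxy-3-(4-hydroxy-3-iodophenyl)-4H-chromen-4-one F2. Double Mitsunobu etherification with 5 would give 3-{3-iodo-4-[2-(trimethylsilyl)ethoxy]phenyl}-7-[2-(trimethylsilyl)ethoxy]-4H-chromen-4-one F3. Sonogashira coupling of F3 with 9 (Pd(PPh3)2Cl2, CuI, Et3N, THF) would give 12. The oxygen is then bought with the arylacetic acid and only the C3'–C1'' bond is made by palladium.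

**Step 3.**
- **Risk.** The aldehyde may self-condense under the strong base before O-sulfonylation. The less reactive geometric isomer of 8 may eliminate incompletely. Base-mediated alkyne–allene isomerisation through C3 would erode the stereocenter. The volatile hydrocarbon may be lost on isolation.
- **Fallback.** It sets out from 7 and returns at 9 by a different construction of the triple bond. Condensation of 7 with piperidine (K2CO3) would give (R,E)-1-(3,7-dimethylocta-1,6-dien-1-yl)piperidine F4. Copper-catalysed aerobic cleavage of the enamine double bond (CuCl, O2, MeCN) would give (R)-2,6-dimethylhept-5-enal F5. Ohira–Bestmann homologation (dimethyl (1-diazo-2-oxopropyl)phosphonate, K2CO3, MeOH, 0 °C) would return 9. Here the α-stereocenter of F5 must be watched for epimerisation.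

**Step 7.**
- **Risk.** Fragmentation of the more electron-rich, ortho-flanked 4'-ether may be slow and require prolonged heating, during which basic fluoride and phenoxide could open the chromone at C2 or isomerise the Z-styrene.
- **Fallback.** It changes the protecting group instead of the cleavage conditions, sets out from 1 and returns at 14. F2, made from 1 as described for step 5, would be silylated (triisopropylsilyl chloride, imidazole, DMF) to 3-{3-iodo-4-[(triisopropylsilyl)oxy]phenyl}-7-[(triisopropylsilyl)oxy]-4H-chromen-4-one F6. Sonogashira coupling with 9 would give 3-{3-[(3R)-3,7-dimethyloct-6-en-1-yn-1-yl]-4-[(triisopropylsilyl)oxy]phenyl}-7-[(triisopropylsilyl)oxy]-4H-chromen-4-one F7. Semihydrogenation as in step 6 would give 3-{3-[(1Z,3R)-3,7-dimethylocta-1,6-dien-1-yl]-4-[(triisopropylsilyl)oxy]phenyl}-7-[(triisopropylsilyl)oxy]-4H-chromen-4-one F8. Buffered fluoride (Bu4NF, AcOH, THF, 0 °C) would release 14. This gives up the three-component step.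

**Step 6.**
- **Risk.** Over-reduction of the chain may occur, or the reaction may stall because the alkyne is flanked by an ortho-alkoxyaryl group and a branched carbon. Slow Z to E isomerisation is possible on long contact with the catalyst.
- **Fallback.** It sets out from 12 and returns at 13 and makes no new compound (F0). Catalytic hydrogenation is replaced by a stoichiometric electron-transfer reduction with zinc activated by Cu(OAc)2 and AgNO3 in aqueous methanol. This reduces aryl-conjugated alkynes to Z alkenes and cannot hydrogenate the isolated C6''=C7'' alkene.

## Further compounds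

F1 | step 5 | 1-(2,4-dihydroxyphenyl)-2-(4-hydroxy-3-iodophenyl)ethanone | O=C(Cc1ccc(O)c(I)c1)c1ccc(O)cc1O
F2 | step 5 | 7-hydroxy-3-(4-hydroxy-3-iodophenyl)-4H-chromen-4-one | O=c1c(-c2ccc(O)c(I)c2)coc2cc(O)ccc12
F3 | step 5 | 3-{3-iodo-4-[2-(trimethylsilyl)ethoxy]phenyl}-7-[2-(trimethylsilyl)ethoxy]-4H-chromen-4-one | C[Si](C)(C)CCOc1ccc2c(c1)occ(-c1ccc(OCC[Si](C)(C)C)c(I)c1)c2=O
F4 | step 3 | (R,E)-1-(3,7-dimethylocta-1,6-dien-1-yl)piperidine | CC(C)=CCC[C@@H](C)/C=C/N1CCCCC1
F5 | step 3 | (R)-2,6-dimethylhept-5-enal | CC(C)=CCC[C@@H](C)C=O
F6 | step 7 | 3-{3-iodo-4-[(triisopropylsilyl)oxy]phenyl}-7-[(triisopropylsilyl)oxy]-4H-chromen-4-one | CC(C)[Si](Oc1ccc2c(c1)occ(-c1ccc(O[Si](C(C)C)(C(C)C)C(C)C)c(I)c1)c2=O)(C(C)C)C(C)C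
F7 | step 7 | 3-{3-[(3R)-3,7-dimethyloct-6-en-1-yn-1-yl]-4-[(triisopropylsilyl)oxy]phenyl}-7-[(triisopropylsilyl)oxy]-4H-chromen-4-one | CC(C)=CCC[C@@H](C)C#Cc1cc(-c2coc3cc(O[Si](C(C)C)(C(C)C)C(C)C)ccc3c2=O)ccc1O[Si](C(C)C)(C(C)C)C(C)C
F8 | step 7 | 3-{3-[(1Z,3R)-3,7-dimethylocta-1,6-dien-1-yl]-4-[(triisopropylsilyl)oxy]phenyl}-7-[(triisopropylsilyl)oxy]-4H-chromen-4-one | CC(C)=CCC[C@@H](C)/C=C\c1cc(-c2coc3cc(O[Si](C(C)C)(C(C)C)C(C)C)ccc3c2=O)ccc1O[Si](C(C)C)(C(C)C)C(C)C
F0 | step 6 | none | none
A1 | alternative 1 | 4-bromo-2-vinylphenyl (R)-4-methylhex-5-enoate | C=C[C@H](C)CCC(=O)Oc1ccc(Br)cc1C=C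
A2 | alternative 1 | (5R,6Z)-9-bromo-5-methyl-4,5-dihydro-1-benzoxonin-2(3H)-one (nine-membered benzo-fused lactone) | C[C@@H]1CCC(=O)Oc2ccc(Br)cc2/C=C\1
A3 | alternative 2 | 7,4'-bis(allyloxy)-3'-[(R)-3,7-dimethyloct-6-en-1-ynyl]-5-(triflyloxy)isoflavone | CC(C)=CCC[C@@H](C)C#Cc1cc(-c2coc3cc(OCC=C)cc(OS(=O)(=O)C(F)(F)F)c3c2=O)ccc1OCC=C
A4 | alternative 2 | 5-(allyloxy)-2-(trimethylsilyl)-1,3-phenylene bis(trifluoromethanesulfonate) | C=CCOc1cc(OS(=O)(=O)C(F)(F)F)c([Si](C)(C)C)c(OS(=O)(=O)C(F)(F)F)c1
A5 | alternative 2 | methyl 2-{4-(allyloxy)-3-[(R)-3,7-dimethyloct-6-en-1-ynyl]phenyl}-3-hydroxyacrylate | CC(C)=CCC[C@@H](C)C#Cc1cc(C(=CO)C(=O)OC)ccc1OCC=C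
A6 | alternative 3 | bis(tert-butyldimethylsilyl) ether of the target | CC(C)=CCC[C@@H](C)/C=C\c1cc(-c2coc3cc(O[Si](C)(C)C(C)(C)C)ccc3c2=O)ccc1O[Si](C)(C)C(C)(C)C
A7 | alternative 3 | 1-[4-(tert-butyldimethylsilyloxy)-2-hydroxyphenyl]-2-{4-(tert-butyldimethylsilyloxy)-3-[(1Z,3R)-3,7-dimethylocta-1,6-dien-1-yl]phenyl}-2-(triphenylphosphoranylidene)ethanone | CC(C)=CCC[C@@H](C)/C=C\c1cc(C(=P(c2ccccc2)(c2ccccc2)c2ccccc2)C(=O)c2ccc(O[Si](C)(C)C(C)(C)C)cc2O)ccc1O[Si](C)(C)C(C)(C)C
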